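The route rests on disconnecting the C1–C10 bond of the ten-membered carbocycle: the cis-1,10-diol, whose secondary C1 carbinol and tertiary C10 methyl carbinol each stand 1,3-anti to an oxygen already present (C3–OH, C8–O). A hydroxyl-directed SmI2 pinacol macrocyclisation of a seco keto aldehyde (C1 aldehyde, C10 methyl ketone) closes this ring and sets C1 and C10 in one operation. The precursor already holds the trans-fused γ-lactone, the Z C4=C5 alkene, the C8 angelate and a free C3 hydroxyl; the exocyclic methylene is masked as a Mannich base. C3 is set by catalytic alkynylation, C6/C7 by an Evans aldol, C8 by a proline aldol.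

Key step: step 15

Remark: germacrane atom numbers are used throughout (C1–C10 ring carbons, C11/C12/C13 lactone α-carbon, carbonyl carbon and methylene carbon, C14 methyl on C10, C15 methyl on C4). The (R,R) enantiomer of ProPhenol is assumed to be the one that delivers the 4S carbinol in step 1; otherwise its antipode is used.

Step 1
Reactants: 1 3-[(tert-butyldimethylsilyl)oxy]propanal; 2 methyl propiolate
Product: 3 methyl (4S)-6-[(tert-butyldimethylsilyl)oxy]-4-hydroxyhex-2-ynoate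
Conditions: Me2Zn, (R,R)-ProPhenol (20 mol%), Ph3PO (40 mol%), toluene, 0 to 4 °C
Reagents that add atoms: none
Why: Zinc–ProPhenol-catalysed asymmetric alkynylation (Trost type) should add the zinc acetylide of the propiolate to one face of the aldehyde inside the dinuclear zinc pocket, which sets C3 (4S in 3) by catalyst control.

Step 2
Reactants: 3 methyl (4S)-6-[(tert-butyldimethylsilyl)oxy]-4-hydroxyhex-2-ynoate
Product: 4 methyl (4S)-4,6-bis[(tert-butyldimethylsilyl)oxy]hex-2-ynoate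
Conditions: TBSCl, imidazole, DMF, 0 °C to rt
Reagents that add atoms: tert-butyldimethylsilyl chloride CC(C)(C)[Si](C)(C)Cl
Why: Standard silylation of the propargylic alcohol protects O3 before the cuprate step and touches no stereocentre.

Step 3
Reactants: 4 methyl (4S)-4,6-bis[(tert-butyldimethylsilyl)oxy]hex-2-ynoate
Product: 5 methyl (2Z,4S)-4,6-bis[(tert-butyldimethylsilyl)oxy]-3-methylhex-2-enoate
Conditions: Me2CuLi (from MeLi and CuI), THF, −78 °C; aq. NH4Cl at −78 °C
Reagents that add atoms: methyllithium [Li]C, used as lithium dimethylcuprate [Li+].C[Cu-]C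
Why: Syn-carbocupration of the ynoate (cuprate conjugate addition, cold quench) should place the new methyl group and hydrogen cis, so C3 and the ester carbon end up cis and the Z C4=C5 geometry is fixed.

Step 4
Reactants: 5 methyl (2Z,4S)-4,6-bis[(tert-butyldimethylsilyl)oxy]-3-methylhex-2-enoate
Product: 6 (2Z,4S)-4,6-bis[(tert-butyldimethylsilyl)oxy]-3-methylhex-2-en-1-ol
Conditions: i-Bu2AlH (2.2 equiv), CH2Cl2, −78 °C; Rochelle salt
Reagents that add atoms: none
Why: 1,2-Reduction of the enoate with i-Bu2AlH should give the allylic alcohol without touching the Z alkene or the silyl ethers.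

Step 5
Reactants: 6 (2Z,4S)-4,6-bis[(tert-butyldimethylsilyl)oxy]-3-methylhex-2-en-1-ol
Product: 7 (2Z,4S)-4,6-bis[(tert-butyldimethylsilyl)oxy]-3-methylhex-2-enal
Conditions: activated MnO2, CH2Cl2, rt, used at once
Reagents that add atoms: none
Why: MnO2 oxidation of the allylic alcohol is neutral and should keep the Z geometry of the enal.

Step 6
Reactants: 8 (4R)-4-benzyl-1,3-oxazolidin-2-one; 9 methyl 4-chloro-4-oxobutanoate
Product: 10 methyl 4-[(4R)-4-benzyl-2-oxo-1,3-oxazolidin-3-yl]-4-oxobutanoate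
Conditions: n-BuLi, THF, −78 °C; then 9, −78 to 0 °C
Reagents that add atoms: none
Why: N-Acylation of the lithiated Evans auxiliary with the acid chloride should give the succinate imide.

Step 7
Reactants: 10 methyl 4-[(4R)-4-benzyl-2-oxo-1,3-oxazolidin-3-yl]-4-oxobutanoate; 7 (2Z,4S)-4,6-bis[(tert-butyldimethylsilyl)oxy]-3-methylhex-2-enal
Product: 12 (4R)-4-benzyl-3-{[(2S,3R)-2-{(1Z,3S)-3,5-bis[(tert-butyldimethylsilyl)oxy]-2-methylpent-1-en-1-yl}-5-oxooxolan-3-yl]carbonyl}-1,3-oxazolidin-2-one, via aldol adduct 11 (not isolated)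
Conditions: Bu2BOTf, i-Pr2NEt, CH2Cl2, 0 °C; 7, −78 to 0 °C; pH 7 buffer, MeOH, H2O2; then PPTS (cat.), CH2Cl2, rt
Reagents that add atoms: none
Why: Evans syn-aldol through the Z-boron enolate and a Zimmerman–Traxler chair, with the benzyl group of the (R)-auxiliary shielding one enolate face, should set C6 and C7, and the new C6 hydroxyl then closes the γ-lactone on the methyl ester, so the syn adduct becomes the trans-disubstituted lactone.

Step 8
Reactants: 12 (4R)-4-benzyl-3-{[(2S,3R)-2-{(1Z,3S)-3,5-bis[(tert-butyldimethylsilyl)oxy]-2-methylpent-1-en-1-yl}-5-oxooxolan-3-yl]carbonyl}-1,3-oxazolidin-2-one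
Product: 13 (4R)-4-benzyl-3-{[(2S,3R,4S)-2-{(1Z,3S)-3,5-bis[(tert-butyldimethylsilyl)oxy]-2-methylpent-1-en-1-yl}-4-[(dimethylamino)methyl]-5-oxooxolan-3-yl]carbonyl}-1,3-oxazolidin-2-one
Conditions: LiN(i-Pr)2 (1.05 equiv), THF, −78 °C; then Eschenmoser's salt, −78 to −20 °C
Reagents that add atoms: N,N-dimethylmethyleneiminium iodide (Eschenmoser's salt) C=[N+](C)C.[I-]
Why: Kinetic deprotonation should occur at the lactone α-CH2 (C11), because the imide α-hydrogen at C7 is held in the carbonyl plane by allylic 1,3-strain, and the Mannich reaction of the lithium enolate then takes place anti to the C7 substituent (C11 trans; this centre is erased in step 16).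

Step 9
Reactants: 13 (4R)-4-benzyl-3-{[(2S,3R,4S)-2-{(1Z,3S)-3,5-bis[(tert-butyldimethylsilyl)oxy]-2-methylpent-1-en-1-yl}-4-[(dimethylamino)methyl]-5-oxooxolan-3-yl]carbonyl}-1,3-oxazolidin-2-one
Product: 14 S-ethyl (2S,3R,4S)-2-{(1Z,3S)-3,5-bis[(tert-butyldimethylsilyl)oxy]-2-methylpent-1-en-1-yl}-4-[(dimethylamino)methyl]-5-oxooxolane-3-carbothioate
Conditions: EtSH, n-BuLi, THF, −20 to 0 °C; aq. NH4Cl
Reagents that add atoms: ethanethiol CCS, used as lithium ethanethiolate
Why: Acyl transfer from the imide to the soft, weakly basic thiolate should release the auxiliary and give the thioester without epimerising C7.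

Step 10
Reactants: 14 S-ethyl (2S,3R,4S)-2-{(1Z,3S)-3,5-bis[(tert-butyldimethylsilyl)oxy]-2-methylpent-1-en-1-yl}-4-[(dimethylamino)methyl]-5-oxooxolane-3-carbothioate
Product: 15 (2S,3R,4S)-2-{(1Z,3S)-3,5-bis[(tert-butyldimethylsilyl)oxy]-2-methylpent-1-en-1-yl}-4-[(dimethylamino)methyl]-5-oxooxolane-3-carbaldehyde
Conditions: Et3SiH, 10% Pd/C, acetone, rt, used crude
Reagents that add atoms: none
Why: Fukuyama reduction of the thioester should stop at the aldehyde (C8) and leave the lactone and the trisubstituted alkene intact.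

Step 11
Reactants: 15 (2S,3R,4S)-2-{(1Z,3S)-3,5-bis[(tert-butyldimethylsilyl)oxy]-2-methylpent-1-en-1-yl}-4-[(dimethylamino)methyl]-5-oxooxolane-3-carbaldehyde
Product: 16 (3S,4S,5S)-5-{(1Z,3S)-3,5-bis[(tert-butyldimethylsilyl)oxy]-2-methylpent-1-en-1-yl}-3-[(dimethylamino)methyl]-4-[(1R)-1-hydroxy-3-oxobutyl]oxolan-2-one
Conditions: L-proline (30 mol%), acetone/DMSO 1:4, rt
Reagents that add atoms: acetone CC(C)=O
Why: The List–Barbas direct aldol (enamine catalysis, α-branched aldehyde) should deliver the acetone enamine to the Re face of C8 through the acid-bound transition state, which sets 8R by catalyst control, reinforced by the Felkin–Anh preference of C7.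

Step 12
Reactants: 16 (3S,4S,5S)-5-{(1Z,3S)-3,5-bis[(tert-butyldimethylsilyl)oxy]-2-methylpent-1-en-1-yl}-3-[(dimethylamino)methyl]-4-[(1R)-1-hydroxy-3-oxobutyl]oxolan-2-one; 17 angelic acid, (2Z)-2-methylbut-2-enoic acid
Product: 19 (1R)-1-[(2S,3S,4S)-2-{(1Z,3S)-3,5-bis[(tert-butyldimethylsilyl)oxy]-2-methylpent-1-en-1-yl}-4-[(dimethylamino)methyl]-5-oxooxolan-3-yl]-3-oxobutyl (2Z)-2-methylbut-2-enoate, via mixed anhydride 18 (not isolated)
Conditions: 17, 2,4,6-Cl3C6H2COCl, Et3N, toluene, rt; then 16, DMAP (0.2 equiv), toluene, rt to 40 °C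
Reagents that add atoms: 2,4,6-trichlorobenzoyl chloride O=C(Cl)c1c(Cl)cc(Cl)cc1Cl (its atoms stay in 18 only)
Why: Yamaguchi esterification through the mixed anhydride should acylate the only free hydroxyl (C8–OH) with retention at C8, and the low temperature keeps the angelate from isomerising to the tiglate.

Step 13
Reactants: 19 (1R)-1-[(2S,3S,4S)-2-{(1Z,3S)-3,5-bis[(tert-butyldimethylsilyl)oxy]-2-methylpent-1-en-1-yl}-4-[(dimethylamino)methyl]-5-oxooxolan-3-yl]-3-oxobutyl (2Z)-2-methylbut-2-enoate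
Product: 20 (1R)-1-[(2S,3S,4S)-2-[(1Z,3S)-3,5-dihydroxy-2-methylpent-1-en-1-yl]-4-[(dimethylamino)methyl]-5-oxooxolan-3-yl]-3-oxobutyl (2Z)-2-methylbut-2-enoate
Conditions: HF·pyridine, pyridine, THF, 0 °C to rt
Reagents that add atoms: none
Why: Buffered fluoride desilylation should remove both TBS groups without touching the lactone, the angelate or the β-acyloxy ketone.

Step 14
Reactants: 20 (1R)-1-[(2S,3S,4S)-2-[(1Z,3S)-3,5-dihydroxy-2-methylpent-1-en-1-yl]-4-[(dimethylamino)methyl]-5-oxooxolan-3-yl]-3-oxobutyl (2Z)-2-methylbut-2-enoate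
Product: 21 (1R)-1-[(2S,3S,4S)-4-[(dimethylamino)methyl]-2-[(1Z,3S)-3-hydroxy-2-methyl-5-oxopent-1-en-1-yl]-5-oxooxolan-3-yl]-3-oxobutyl (2Z)-2-methylbut-2-enoate
Conditions: TEMPO (10 mol%), PhI(OAc)2, AcOH (1.1 equiv), CH2Cl2, 0 °C; NaHCO3 work-up, used crude
Reagents that add atoms: none
Why: TEMPO/PhI(OAc)2 oxidation is selective for the primary C1 alcohol over the hindered secondary allylic C3 alcohol and stops at the aldehyde, while the acid keeps the amine protonated.

Step 15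
Reactants: 21 (1R)-1-[(2S,3S,4S)-4-[(dimethylamino)methyl]-2-[(1Z,3S)-3-hydroxy-2-methyl-5-oxopent-1-en-1-yl]-5-oxooxolan-3-yl]-3-oxobutyl (2Z)-2-methylbut-2-enoate
Product: 22 (1S,3S,4Z,6S,7S,8R,10R,11S)-8-angeloyloxy-13-(dimethylamino)-1,3,10-trihydroxygermacr-4-en-12,6-olide
Conditions: SmI2 (3 equiv, 0.1 M in THF), THF, −78 to −20 °C, slow addition of 21 to a final 2 mM; aq. NaHCO3/Rochelle salt
Reagents that add atoms: none
Why: Electron transfer from SmI2 to the C1 aldehyde should give a samarium ketyl held in a six-membered chelate by the free C3 hydroxyl, which adds to the C10 ketone activated on the same trivalent samarium centre, and a second electron gives the samarium diolate (hydroxyl-directed intramolecular keto-aldehyde pinacol coupling; the closest known type is the SmI2 or low-valent titanium pinacol macrocyclisation). The ten-membered carbocycle closes by a 10-exo-trig addition of the C1 ketyl radical to the C10 carbonyl carbon, the Z C4=C5 alkene and the trans-fused lactone turning the two chain ends towards each other. C1 is controlled by the C3 stereocentre through the chelate (1,3-anti C–C bond formation), and C10 by the samarium bridge between O1 and the ketone oxygen, which should put both oxygens on one face with the C10 methyl group pointing outwards (cis-diol, 1,3-anti to O8). The step needs chemoselective reduction of the aldehyde in the presence of ketone, lactone and angelate, secured by the absence of HMPA and the low temperature, and ring closure over dimerisation, secured by high dilution and slow addition.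

Step 16
Reactants: 22 (1S,3S,4Z,6S,7S,8R,10R,11S)-8-angeloyloxy-13-(dimethylamino)-1,3,10-trihydroxygermacr-4-en-12,6-olide
Product: 24 (1S,3S,4Z,6S,7S,8R,10R)-8-angeloyloxy-1,3,10-trihydroxygermacra-4,11(13)-dien-12,6-olide, via ammonium iodide 23 (not isolated)
Conditions: MeI, MeOH, rt; then aq. NaHCO3, CH2Cl2, rt
Reagents that add atoms: iodomethane CI (its methyl group stays in 23 only)
Why: N-Methylation gives the quaternary ammonium salt, which should undergo mild base-induced β-elimination (Hofmann type, through the lactone enolate) to unveil the C11=C13 methylene, erasing C11 and leaving every other centre and the angelate untouched.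

Compound list
1 | 3-[(tert-butyldimethylsilyl)oxy]propanal | O=CCCO[Si](C)(C)C(C)(C)C | starting material
2 | methyl propiolate | C#CC(=O)OC | starting material
3 | methyl (4S)-6-[(tert-butyldimethylsilyl)oxy]-4-hydroxyhex-2-ynoate | COC(=O)C#C[C@@H](O)CCO[Si](C)(C)C(C)(C)C | intermediate
4 | methyl (4S)-4,6-bis[(tert-butyldimethylsilyl)oxy]hex-2-ynoate | COC(=O)C#C[C@@H](O[Si](C)(C)C(C)(C)C)CCO[Si](C)(C)C(C)(C)C | intermediate
5 | methyl (2Z,4S)-4,6-bis[(tert-butyldimethylsilyl)oxy]-3-methylhex-2-enoate | COC(=O)/C=C(/C)[C@@H](O[Si](C)(C)C(C)(C)C)CCO[Si](C)(C)C(C)(C)C | intermediate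
6 | (2Z,4S)-4,6-bis[(tert-butyldimethylsilyl)oxy]-3-methylhex-2-en-1-ol | OC/C=C(/C)[C@@H](O[Si](C)(C)C(C)(C)C)CCO[Si](C)(C)C(C)(C)C | intermediate
7 | (2Z,4S)-4,6-bis[(tert-butyldimethylsilyl)oxy]-3-methylhex-2-enal | O=C/C=C(/C)[C@@H](O[Si](C)(C)C(C)(C)C)CCO[Si](C)(C)C(C)(C)C | intermediate
8 | (4R)-4-benzyl-1,3-oxazolidin-2-one | O=C1N[C@H](Cc2ccccc2)CO1 | starting material
9 | methyl 4-chloro-4-oxobutanoate | COC(=O)CCC(Cl)=O | starting material
10 | methyl 4-[(4R)-4-benzyl-2-oxo-1,3-oxazolidin-3-yl]-4-oxobutanoate | COC(=O)CCC(=O)N1[C@H](Cc2ccccc2)COC1=O | intermediate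
11 | aldol adduct, methyl (3R,4S,5Z,7S)-3-{[(4R)-4-benzyl-2-oxo-1,3-oxazolidin-3-yl]carbonyl}-7,9-bis[(tert-butyldimethylsilyl)oxy]-4-hydroxy-6-methylnon-5-enoate | COC(=O)C[C@@H](C(=O)N1[C@H](Cc2ccccc2)COC1=O)[C@@H](O)/C=C(/C)[C@@H](O[Si](C)(C)C(C)(C)C)CCO[Si](C)(C)C(C)(C)C | intermediate (not isolated)
12 | (4R)-4-benzyl-3-{[(2S,3R)-2-{(1Z,3S)-3,5-bis[(tert-butyldimethylsilyl)oxy]-2-methylpent-1-en-1-yl}-5-oxooxolan-3-yl]carbonyl}-1,3-oxazolidin-2-one | O=C1C[C@@H](C(=O)N2[C@H](Cc3ccccc3)COC2=O)[C@H](/C=C(/C)[C@@H](O[Si](C)(C)C(C)(C)C)CCO[Si](C)(C)C(C)(C)C)O1 | intermediate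
13 | (4R)-4-benzyl-3-{[(2S,3R,4S)-2-{(1Z,3S)-3,5-bis[(tert-butyldimethylsilyl)oxy]-2-methylpent-1-en-1-yl}-4-[(dimethylamino)methyl]-5-oxooxolan-3-yl]carbonyl}-1,3-oxazolidin-2-one | O=C1[C@H](CN(C)C)[C@@H](C(=O)N2[C@H](Cc3ccccc3)COC2=O)[C@H](/C=C(/C)[C@@H](O[Si](C)(C)C(C)(C)C)CCO[Si](C)(C)C(C)(C)C)O1 | intermediate
14 | S-ethyl (2S,3R,4S)-2-{(1Z,3S)-3,5-bis[(tert-butyldimethylsilyl)oxy]-2-methylpent-1-en-1-yl}-4-[(dimethylamino)methyl]-5-oxooxolane-3-carbothioate | O=C1[C@H](CN(C)C)[C@@H](C(=O)SCC)[C@H](/C=C(/C)[C@@H](O[Si](C)(C)C(C)(C)C)CCO[Si](C)(C)C(C)(C)C)O1 | intermediate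
15 | (2S,3R,4S)-2-{(1Z,3S)-3,5-bis[(tert-butyldimethylsilyl)oxy]-2-methylpent-1-en-1-yl}-4-[(dimethylamino)methyl]-5-oxooxolane-3-carbaldehyde | O=C1[C@H](CN(C)C)[C@@H](C=O)[C@H](/C=C(/C)[C@@H](O[Si](C)(C)C(C)(C)C)CCO[Si](C)(C)C(C)(C)C)O1 | intermediate
16 | (3S,4S,5S)-5-{(1Z,3S)-3,5-bis[(tert-butyldimethylsilyl)oxy]-2-methylpent-1-en-1-yl}-3-[(dimethylamino)methyl]-4-[(1R)-1-hydroxy-3-oxobutyl]oxolan-2-one | O=C1[C@H](CN(C)C)[C@@H]([C@H](O)CC(C)=O)[C@H](/C=C(/C)[C@@H](O[Si](C)(C)C(C)(C)C)CCO[Si](C)(C)C(C)(C)C)O1 | intermediate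
17 | angelic acid, (2Z)-2-methylbut-2-enoic acid | C/C=C(/C)C(=O)O | starting material
18 | mixed anhydride, (2Z)-2-methylbut-2-enoic 2,4,6-trichlorobenzoic anhydride | C/C=C(/C)C(=O)OC(=O)c1c(Cl)cc(Cl)cc1Cl | intermediate (not isolated)
19 | (1R)-1-[(2S,3S,4S)-2-{(1Z,3S)-3,5-bis[(tert-butyldimethylsilyl)oxy]-2-methylpent-1-en-1-yl}-4-[(dimethylamino)methyl]-5-oxooxolan-3-yl]-3-oxobutyl (2Z)-2-methylbut-2-enoate | O=C1[C@H](CN(C)C)[C@@H]([C@H](OC(=O)/C(C)=C\C)CC(C)=O)[C@H](/C=C(/C)[C@@H](O[Si](C)(C)C(C)(C)C)CCO[Si](C)(C)C(C)(C)C)O1 | intermediate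
20 | (1R)-1-[(2S,3S,4S)-2-[(1Z,3S)-3,5-dihydroxy-2-methylpent-1-en-1-yl]-4-[(dimethylamino)methyl]-5-oxooxolan-3-yl]-3-oxobutyl (2Z)-2-methylbut-2-enoate | O=C1[C@H](CN(C)C)[C@@H]([C@H](OC(=O)/C(C)=C\C)CC(C)=O)[C@H](/C=C(/C)[C@@H](O)CCO)O1 | intermediate
21 | (1R)-1-[(2S,3S,4S)-4-[(dimethylamino)methyl]-2-[(1Z,3S)-3-hydroxy-2-methyl-5-oxopent-1-en-1-yl]-5-oxooxolan-3-yl]-3-oxobutyl (2Z)-2-methylbut-2-enoate | O=C1[C@H](CN(C)C)[C@@H]([C@H](OC(=O)/C(C)=C\C)CC(C)=O)[C@H](/C=C(/C)[C@@H](O)CC=O)O1 | intermediate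
22 | (1S,3S,4Z,6S,7S,8R,10R,11S)-8-angeloyloxy-13-(dimethylamino)-1,3,10-trihydroxygermacr-4-en-12,6-olide | CN(C)C[C@H]1C(=O)O[C@H]2/C=C(/C)[C@@H](O)C[C@H](O)[C@](C)(O)C[C@@H](OC(=O)/C(C)=C\C)[C@H]12 | intermediate
23 | ammonium iodide, N,N,N-trimethylammonium iodide of 22 | C[N+](C)(C)C[C@H]1C(=O)O[C@H]2/C=C(/C)[C@@H](O)C[C@H](O)[C@](C)(O)C[C@@H](OC(=O)/C(C)=C\C)[C@H]12.[I-] | intermediate (not isolated)
24 | (1S,3S,4Z,6S,7S,8R,10R)-8-angeloyloxy-1,3,10-trihydroxygermacra-4,11(13)-dien-12,6-olide | C=C1C(=O)O[C@H]2/C=C(/C)[C@@H](O)C[C@H](O)[C@](C)(O)C[C@@H](OC(=O)/C(C)=C\C)[C@H]12 | target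

Total step count: 16. Longest linear sequence: 15 steps (steps 1–5 and 7–16); step 6 is a one-step side branch.

Steps most likely to fail

Step 15 (pinacol macrocyclisation). The ketyl may be reduced further to the acyclic alcohol or couple between molecules faster than it closes the ten-membered ring, and facial selectivity at C1 or C10 may be poor. Fallback, from 21 back to 22: methylenation of both carbonyl groups with the Takai–Lombardo reagent (Zn, CH2Br2, TiCl4, THF/CH2Cl2, 0 °C) would give the diene F1. Ring-closing metathesis (second-generation Grubbs catalyst, substrate as its camphorsulfonate salt, toluene, 80 °C, 1 mM) would then form the same C1–C10 bond as a Z double bond in the cyclodecadiene F2. OsO4 (cat.)/NMO syn-dihydroxylation of this most electron-rich alkene from the outer face of the ring would give the cis-diol 22.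

Step 8 (Mannich reaction on the lactone imide). Deprotonation may occur at C7 next to the imide instead of at C11, followed by β-elimination of the lactone carboxylate. Fallback, from 12 back to 15: reductive removal of the auxiliary with LiBH4 (THF, 1 equiv H2O, 0 °C) would give the primary alcohol F3, and TESCl/imidazole would give the triethylsilyl ether F4. With the lactone now the only enolisable carbonyl group, LiN(i-Pr)2 then Eschenmoser's salt would give the Mannich base F5. PPTS/MeOH at 0 °C would remove the primary TES group selectively to give the amino alcohol F6, and Parikh–Doering oxidation (SO3·pyridine, DMSO, Et3N) would give aldehyde 15.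

Step 11 (proline aldol). The enolisable aldehyde may lose the lactone carboxylate by β-elimination or epimerise at C7, and facial selectivity at C8 may be poor. Fallback, from 15 back to 16: Brown allylation with B-allyldiisopinocampheylborane prepared from (−)-α-pinene (Et2O, −78 °C, ethanolamine work-up) would set C8 under reagent control and give the homoallylic alcohol F7. Tsuji–Wacker oxidation of its terminal alkene (PdCl2 cat., CuCl, O2, DMF/H2O, amine as its hydrochloride) would give the methyl ketone 16.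

Further compounds
F1 | step 15 | (1R)-1-[(2S,3S,4S)-4-[(dimethylamino)methyl]-2-[(1Z,3S)-3-hydroxy-2-methylhexa-1,5-dien-1-yl]-5-oxooxolan-3-yl]-3-methylbut-3-en-1-yl (2Z)-2-methylbut-2-enoate | O=C1[C@H](CN(C)C)[C@@H]([C@H](OC(=O)/C(C)=C\C)CC(C)=C)[C@H](/C=C(/C)[C@@H](O)CC=C)O1
F2 | step 15 | (1(10)Z,3S,4Z,6S,7S,8R,11S)-8-angeloyloxy-13-(dimethylamino)-3-hydroxygermacra-1(10),4-dien-12,6-olide | CN(C)C[C@H]1C(=O)O[C@H]2/C=C(/C)[C@@H](O)C/C=C(/C)C[C@@H](OC(=O)/C(C)=C\C)[C@H]12
F3 | step 8 | (4S,5S)-5-{(1Z,3S)-3,5-bis[(tert-butyldimethylsilyl)oxy]-2-methylpent-1-en-1-yl}-4-(hydroxymethyl)oxolan-2-one | O=C1C[C@@H](CO)[C@H](/C=C(/C)[C@@H](O[Si](C)(C)C(C)(C)C)CCO[Si](C)(C)C(C)(C)C)O1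
F4 | step 8 | (4S,5S)-5-{(1Z,3S)-3,5-bis[(tert-butyldimethylsilyl)oxy]-2-methylpent-1-en-1-yl}-4-{[(triethylsilyl)oxy]methyl}oxolan-2-one | O=C1C[C@@H](CO[Si](CC)(CC)CC)[C@H](/C=C(/C)[C@@H](O[Si](C)(C)C(C)(C)C)CCO[Si](C)(C)C(C)(C)C)O1
F5 | step 8 | (3S,4S,5S)-5-{(1Z,3S)-3,5-bis[(tert-butyldimethylsilyl)oxy]-2-methylpent-1-en-1-yl}-3-[(dimethylamino)methyl]-4-{[(triethylsilyl)oxy]methyl}oxolan-2-one | O=C1[C@H](CN(C)C)[C@@H](CO[Si](CC)(CC)CC)[C@H](/C=C(/C)[C@@H](O[Si](C)(C)C(C)(C)C)CCO[Si](C)(C)C(C)(C)C)O1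
F6 | step 8 | (3S,4S,5S)-5-{(1Z,3S)-3,5-bis[(tert-butyldimethylsilyl)oxy]-2-methylpent-1-en-1-yl}-3-[(dimethylamino)methyl]-4-(hydroxymethyl)oxolan-2-one | O=C1[C@H](CN(C)C)[C@@H](CO)[C@H](/C=C(/C)[C@@H](O[Si](C)(C)C(C)(C)C)CCO[Si](C)(C)C(C)(C)C)O1
F7 | step 11 | (3S,4S,5S)-5-{(1Z,3S)-3,5-bis[(tert-butyldimethylsilyl)oxy]-2-methylpent-1-en-1-yl}-3-[(dimethylamino)methyl]-4-[(1R)-1-hydroxybut-3-en-1-yl]oxolan-2-one | O=C1[C@H](CN(C)C)[C@@H]([C@H](O)CC=C)[C@H](/C=C(/C)[C@@H](O[Si](C)(C)C(C)(C)C)CCO[Si](C)(C)C(C)(C)C)O1
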